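**Retrosynthetic overview**
1. Ring B is closed last, on a carboxylic acid at C7' (vinylogous Claisen condensation, then enol lactonisation; bonds C6'–C5' and O1'–C2'), after the reductive step, in which a 2-pyranone would be at risk.
2. That acid carbon (C6') and the 2-phenylethyl group both come out of one temporary ring, a 2-phenyltetrahydropyran C6–C7–C8–O–C6'–C7', by hydrogenolysis of its benzylic C8–O bond; this also erases the auxiliary stereocentre C8.
3. Key disconnection: cyclobutane bonds C5–C8' and C6–C7', made together by an intramolecular triplet-sensitised [2+2] photocycloaddition of a cinnamyl ether onto the 5,6-double bond of a 4-methoxy-2-pyranone; it closes the tether ring and the four-membered ring and sets C5, C6, C7' and C8' from the single centre C8.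
4. Feature that makes this possible: in the target the C6 side chain (C7–C8) and the C7' substituent (C6') are cis on neighbouring cyclobutane carbons, and C8 is benzylic, so an oxygen bridge C8–O–C6' gives a strain-free six-membered ring that hydrogenolysis removes without trace.
5. Ring order: ring A (bought as 4-methoxy-6-methyl-2-pyranone) → tether ring and cyclobutane (step 4) → tether ring opened (step 5) → ring B (step 8).

Key step: step 4

Labels: ring A (lactone fused to the cyclobutane) is O1, C2(=O), C3, C4(OMe), C5, C6; C7H2–C8H2–Ph is the side chain on C6; C8' is the cyclobutane CH(Ph) bonded to C5; C7' is the cyclobutane CH bonded to C6; ring B is O1', C2'–C6', with C6' bonded to C7'. In the bicyclo names, C1 = C6, C6 = C5, C7 = C8', C8 = C7'.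

Assumption: compounds 1, 2, 7 and 14 are taken as commercial, and the facial sense of step 4 is a prediction from a chair model; if the other face reacts, the (R)-alcohol (from the (R,R)-catalyst in step 2) would be used and nothing else changes.

Step 1
Reactants: 1 4-methoxy-6-methyl-2H-pyran-2-one; 2 N-methoxy-N-methylbenzamide
Product: 5 4-methoxy-6-(2-oxo-2-phenylethyl)-2H-pyran-2-one, via lithiated pyranone 3 (not isolated), via tetrahedral lithium adduct 4 (not isolated)
Conditions: LDA (1.1 equiv), THF, −78 °C; then 2, −78 to −40 °C; aq NH4Cl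
Reagents that add atoms: none
Why: Weinreb ketone synthesis on a vinylogous enolate: LDA removes a proton from the C6 methyl group, the dienolate 3 adds to the amide carbonyl, and the chelated adduct 4 holds until the quench, so neither a second addition nor deprotonation of the acidic product can interfere.

Step 2
Reactants: 5 4-methoxy-6-(2-oxo-2-phenylethyl)-2H-pyran-2-one
Product: 6 6-[(2S)-2-hydroxy-2-phenylethyl]-4-methoxy-2H-pyran-2-one
Conditions: RuCl[(S,S)-TsDPEN](p-cymene) (1 mol %), HCO2H/Et3N (5:2), CH2Cl2, 25 °C
Reagents that add atoms: none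
Why: Noyori asymmetric transfer hydrogenation of an aryl alkyl ketone: the phenyl group is recognised by the arene ligand of the divalent ruthenium hydride, so the (S,S)-catalyst should give the (S)-carbinol as with acetophenone, under slightly acidic conditions in which the β-hydroxy pyranone neither dehydrates nor undergoes retro-aldol cleavage.

Step 3
Reactants: 6 6-[(2S)-2-hydroxy-2-phenylethyl]-4-methoxy-2H-pyran-2-one; 7 (E)-cinnamyl bromide
Product: 8 4-methoxy-6-[(2S)-2-phenyl-2-{[(2E)-3-phenylprop-2-en-1-yl]oxy}ethyl]-2H-pyran-2-one
Conditions: Ag2O (2 equiv), 7 (3 equiv), 4 Å molecular sieves, CH2Cl2, 23 °C, dark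
Reagents that add atoms: none
Why: Silver-oxide-promoted Williamson-type O-alkylation: the neutral hydroxyl group displaces the silver-activated allylic bromide at its unsubstituted terminus, so no free alkoxide forms that could cause retro-aldol cleavage or dehydration to the styrylpyranone, and C8 is untouched.

Step 4
Reactants: 8 4-methoxy-6-[(2S)-2-phenyl-2-{[(2E)-3-phenylprop-2-en-1-yl]oxy}ethyl]-2H-pyran-2-one
Product: 10 tricyclic photoadduct (target core carrying the C8–O–C6' tether ring), via triplet 1,4-diradical 9 (not isolated)
Conditions: [Ir(dF(CF3)ppy)2(dtbbpy)]PF6 (1 mol %), degassed MeCN (0.01 mol per litre), blue LEDs (450 nm), 25 °C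
Reagents that add atoms: none
Why: The photoexcited iridium complex (triplet energy near 61 kcal/mol) passes its energy to the β-alkylstyrene unit of 8; the styrene triplet bonds through C7' to C6 of the ground-state pyranone (6-exo-trig closure of the tether ring) and gives the triplet 1,4-diradical 9, with one radical at benzylic C8' and the other at C5, delocalised over the methoxy-enoate, and after intersystem crossing C5–C8' recombination closes the four-membered ring. The closest known reaction types are the visible-light energy-transfer intramolecular [2+2] cycloaddition of styrenes to tethered alkenes and the triplet-sensitised [2+2] cycloaddition of alkenes at the 5,6-double bond of 2-pyranones. The tetrahydropyran tether ring closes in the 6-exo-trig mode (straight and not crossed, because the four-atom tether and the better stabilised diradical both favour the C6–C7' bond), and the cyclobutane closes by radical recombination, necessarily cis-fused to ring A and to the tether ring. The absolute configuration comes from C8: in the chair-like transition state its phenyl group and the styryl terminus C8' are equatorial and ring A is held through axial C5, which opens one face of C6 to C7' and points the C5 p-orbital at C8'. C8' is fixed in the recombination, where its phenyl group should stay trans to C6'H2 across the already complete C7'–C8' bond (the E relationship of the styrene is kept) and so end cis to C4. The step needs facial selectivity on ring A, closure of the allylic radical at C5 and not at C3, and no dimerisation; these rest on the C8 centre (the other facial adduct is a separable diastereomer, not an enantiomer), on the short C5–C8' distance set by the tether ring, and on dilution.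

Step 5
Reactants: 10 tricyclic photoadduct
Product: 11 8-(hydroxymethyl)-5-methoxy-7-phenyl-1-(2-phenylethyl)-2-oxabicyclo[4.2.0]oct-4-en-3-one (ring stereocentres as in 18)
Conditions: H2 (1 atm), Pd(OH)2 on carbon, EtOAc/EtOH, 23 °C
Reagents that add atoms: none
Why: Hydrogenolysis of a benzylic C–O bond: only the C8–O bond of the 2-phenyltetrahydropyran is benzylic, so its cleavage turns C8 into the CH2 of the 2-phenylethyl group (the auxiliary stereocentre disappears) and C6' into a primary alcohol, while the push–pull enol ether of ring A, the tertiary non-benzylic C6–O1 bond and the phenylcyclobutane should stay intact.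

Step 6
Reactants: 11 primary alcohol
Product: 13 5-methoxy-3-oxo-7-phenyl-1-(2-phenylethyl)-2-oxabicyclo[4.2.0]oct-4-ene-8-carboxylic acid (ring stereocentres as in 18), via aldehyde 12 (not isolated)
Conditions: TEMPO (0.2 equiv), PhI(OAc)2 (2.5 equiv), MeCN/H2O (1:1), 23 °C
Reagents that add atoms: water, O
Why: TEMPO/oxoammonium oxidation of the primary alcohol to the aldehyde and, through its hydrate, to the acid under near-neutral conditions that should spare the enol ether and not epimerise C7'.

Step 7
Reactants: 13 carboxylic acid; 14 methyl (2E)-3-methoxybut-2-enoate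
Product: 17 methyl (2E)-3-methoxy-5-[5-methoxy-3-oxo-7-phenyl-1-(2-phenylethyl)-2-oxabicyclo[4.2.0]oct-4-en-8-yl]-5-oxopent-2-enoate (ring stereocentres as in 18), via acyl imidazole 15 (not isolated), via lithium dienolate 16 (not isolated)
Conditions: 13, 1,1'-carbonyldiimidazole, THF, 23 °C; separately 14 (3 equiv), LDA (3 equiv), THF, −78 °C; combine at −78 °C; AcOH quench
Reagents that add atoms: none
Why: Vinylogous Claisen condensation: acyl imidazole 15 acylates the γ-carbon of lithium dienolate 16 (3-alkoxy dienolates react with carbonyl electrophiles at the γ-terminus), the excess dienolate takes up the acidic C5' proton of the product and so stops a second acylation, and at −78 °C neither C7' nor ring A is expected to enolise productively.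

Step 8
Reactants: 17 keto ester
Product: 18 (1R,6S,7S,8S)-5-methoxy-8-(4-methoxy-2-oxo-2H-pyran-6-yl)-7-phenyl-1-(2-phenylethyl)-2-oxabicyclo[4.2.0]oct-4-en-3-one (target)
Conditions: DBU (0.5 equiv), toluene, 80 °C
Reagents that add atoms: none
Why: Enol lactonisation: DBU enolises the ketone towards C5', the enol oxygen adds to the cis-placed methyl ester and expels methanol (6-exo-trig addition–elimination) to give the 4-methoxy-2-pyranone ring B, and C7' should keep its configuration because enolisation towards the cyclobutane would need an exocyclic double bond on the four-membered ring.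

**Compound list**
1 | 4-methoxy-6-methyl-2H-pyran-2-one | COc1cc(C)oc(=O)c1 | starting material
2 | N-methoxy-N-methylbenzamide | CON(C)C(=O)c1ccccc1 | starting material
3 | [(4-methoxy-2-oxo-2H-pyran-6-yl)methyl]lithium (lithium dienolate of 1) | [Li]Cc1cc(OC)cc(=O)o1 | intermediate
4 | lithium 1-[methoxy(methyl)amino]-2-(4-methoxy-2-oxo-2H-pyran-6-yl)-1-phenylethan-1-olate (chelated tetrahedral adduct) | [Li]OC(Cc1cc(OC)cc(=O)o1)(N(C)OC)c1ccccc1 | intermediate
5 | 4-methoxy-6-(2-oxo-2-phenylethyl)-2H-pyran-2-one | COc1cc(CC(=O)c2ccccc2)oc(=O)c1 | intermediate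
6 | 6-[(2S)-2-hydroxy-2-phenylethyl]-4-methoxy-2H-pyran-2-one | COc1cc(C[C@H](O)c2ccccc2)oc(=O)c1 | intermediate
7 | (E)-cinnamyl bromide, [(1E)-3-bromoprop-1-en-1-yl]benzene | BrC/C=C/c1ccccc1 | starting material
8 | 4-methoxy-6-[(2S)-2-phenyl-2-{[(2E)-3-phenylprop-2-en-1-yl]oxy}ethyl]-2H-pyran-2-one | COc1cc(C[C@H](OC/C=C/c2ccccc2)c2ccccc2)oc(=O)c1 | intermediate
9 | triplet 1,4-diradical: tether ring closed by the C6–C7' bond, radical centres at C5 (ring A, delocalised) and C8' (benzylic), C8 (S) | COC1=CC(=O)O[C@]2(C[C@@H](c3ccccc3)OC[C@@H]2[CH]c4ccccc4)[CH]1 | intermediate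
10 | tricyclic photoadduct: core of 18 in which C6 and C7' are bridged by CH2–CH(Ph)–O–CH2 (tether ring; its phenyl-bearing carbon C8 is S and cis to O1 across that ring); C5, C6, C7', C8' as in 18, C8' phenyl trans to C6'H2 and cis to C4 | COC1=CC(=O)O[C@]2(C[C@@H](c3ccccc3)OC[C@@H]2[C@H]4c5ccccc5)[C@H]14 | intermediate
11 | 8-(hydroxymethyl)-5-methoxy-7-phenyl-1-(2-phenylethyl)-2-oxabicyclo[4.2.0]oct-4-en-3-one, ring stereocentres as in 18 | COC1=CC(=O)O[C@]2(CCc3ccccc3)[C@H]1[C@H](c1ccccc1)[C@H]2CO | intermediate
12 | 5-methoxy-3-oxo-7-phenyl-1-(2-phenylethyl)-2-oxabicyclo[4.2.0]oct-4-ene-8-carbaldehyde, ring stereocentres as in 18 | COC1=CC(=O)O[C@]2(CCc3ccccc3)[C@H]1[C@H](c1ccccc1)[C@H]2C=O | intermediate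
13 | 5-methoxy-3-oxo-7-phenyl-1-(2-phenylethyl)-2-oxabicyclo[4.2.0]oct-4-ene-8-carboxylic acid, ring stereocentres as in 18 | COC1=CC(=O)O[C@]2(CCc3ccccc3)[C@H]1[C@H](c1ccccc1)[C@H]2C(=O)O | intermediate
14 | methyl (2E)-3-methoxybut-2-enoate | CO/C(C)=C/C(=O)OC | starting material
15 | 8-(1H-imidazol-1-ylcarbonyl)-5-methoxy-7-phenyl-1-(2-phenylethyl)-2-oxabicyclo[4.2.0]oct-4-en-3-one, ring stereocentres as in 18 | COC1=CC(=O)O[C@]2(CCc3ccccc3)[C@H]1[C@H](c1ccccc1)[C@H]2C(=O)n1ccnc1 | intermediate
16 | lithium 1,3-dimethoxybuta-1,3-dien-1-olate (lithium dienolate of 14) | C=C(OC)C=C(OC)O[Li] | intermediate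
17 | methyl (2E)-3-methoxy-5-[5-methoxy-3-oxo-7-phenyl-1-(2-phenylethyl)-2-oxabicyclo[4.2.0]oct-4-en-8-yl]-5-oxopent-2-enoate, ring stereocentres as in 18 | COC1=CC(=O)O[C@]2(CCc3ccccc3)[C@H]1[C@H](c1ccccc1)[C@H]2C(=O)C/C(OC)=C\C(=O)OC | intermediate
18 | (1R,6S,7S,8S)-5-methoxy-8-(4-methoxy-2-oxo-2H-pyran-6-yl)-7-phenyl-1-(2-phenylethyl)-2-oxabicyclo[4.2.0]oct-4-en-3-one | COC1=CC(=O)O[C@]2(CCc3ccccc3)[C@H]1[C@H](c1ccccc1)[C@H]2c1cc(OC)cc(=O)o1 | target

**Step count**
Total: 8 steps. Longest linear sequence: 8 steps (1 → 18).

**Steps most likely to fail**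

Risk 1, step 4. The six-membered closure of the styrene triplet onto C6 may lose to triplet decay, so that only E/Z isomerisation is seen. The remote C8 centre may also discriminate the two faces of ring A weakly, or the diradical may close at C3 or with the C8' phenyl on the wrong side. The fallback drops the tether and sets out from 1. Lithiation (LDA, through 3) and benzylation with benzyl bromide should give 4-methoxy-6-(2-phenylethyl)-2H-pyran-2-one F1. Condensation of 1 with benzaldehyde (Mg(OMe)2, MeOH, reflux) should give 4-methoxy-6-[(E)-2-phenylethenyl]-2H-pyran-2-one F2. Irradiation of F2 (365 nm, or thioxanthone sensitisation) in the presence of excess F1 should give, beside homodimers of F2 and isomeric adducts, the 5,6/7',8' cross-adduct as the racemate. The racemate is 18 together with ent-18 F3, which is removed by preparative chromatography on a chiral stationary phase. The fallback comes back to the route at 18.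

Risk 2, step 3. Activation of the hydroxyl group may lead to loss of water through the acidic C7 protons or to retro-aldol cleavage, and ionisation of the cinnamyl bromide may give the branched ether. The fallback sets out from 6 and replaces the silver-assisted displacement by acid-catalysed imidate alkylation, with no base present. (E)-Cinnamyl alcohol and trichloroacetonitrile (cat. DBU) give (E)-cinnamyl 2,2,2-trichloroacetimidate F4. Compound 6 and F4 with catalytic TfOH in CH2Cl2/cyclohexane at −20 °C should give the ether. The fallback comes back to the route at 8.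

Risk 3, step 7. Proton transfer from the hindered acyl imidazole or from ring A to the dienolate, α- instead of γ-acylation, or epimerisation at C7' may erode the condensation. The fallback sets out from 13 and uses a neutral silyl dienol ether with late O-methylation. Oxalyl chloride (cat. DMF) gives 5-methoxy-3-oxo-7-phenyl-1-(2-phenylethyl)-2-oxabicyclo[4.2.0]oct-4-ene-8-carbonyl chloride F5. Mukaiyama-type γ-acylation of 1-methoxy-1,3-bis(trimethylsilyloxy)buta-1,3-diene (CH2Cl2, −78 to 20 °C) gives the methyl 3,5-dioxopentanoate F6. DBU in toluene closes it to the 4-hydroxy-2-pyranone F7. Me2SO4 and K2CO3 in acetone methylate the 4-hydroxyl group. The fallback comes back to the route at 18.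

**Further compounds**
F1 | step 4 | 4-methoxy-6-(2-phenylethyl)-2H-pyran-2-one | COc1cc(CCc2ccccc2)oc(=O)c1
F2 | step 4 | 4-methoxy-6-[(E)-2-phenylethenyl]-2H-pyran-2-one | COc1cc(/C=C/c2ccccc2)oc(=O)c1
F3 | step 4 | ent-18, (1S,6R,7R,8R)-5-methoxy-8-(4-methoxy-2-oxo-2H-pyran-6-yl)-7-phenyl-1-(2-phenylethyl)-2-oxabicyclo[4.2.0]oct-4-en-3-one | COC1=CC(=O)O[C@@]2(CCc3ccccc3)[C@@H]1[C@@H](c1ccccc1)[C@@H]2c1cc(OC)cc(=O)o1
F4 | step 3 | (E)-cinnamyl 2,2,2-trichloroacetimidate | N=C(OC/C=C/c1ccccc1)C(Cl)(Cl)Cl
F5 | step 7 | 5-methoxy-3-oxo-7-phenyl-1-(2-phenylethyl)-2-oxabicyclo[4.2.0]oct-4-ene-8-carbonyl chloride, ring stereocentres as in 18 | COC1=CC(=O)O[C@]2(CCc3ccccc3)[C@H]1[C@H](c1ccccc1)[C@H]2C(=O)Cl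
F6 | step 7 | methyl 5-[5-methoxy-3-oxo-7-phenyl-1-(2-phenylethyl)-2-oxabicyclo[4.2.0]oct-4-en-8-yl]-3,5-dioxopentanoate, ring stereocentres as in 18 | COC1=CC(=O)O[C@]2(CCc3ccccc3)[C@H]1[C@H](c1ccccc1)[C@H]2C(=O)CC(=O)CC(=O)OC
F7 | step 7 | 8-(4-hydroxy-2-oxo-2H-pyran-6-yl)-5-methoxy-7-phenyl-1-(2-phenylethyl)-2-oxabicyclo[4.2.0]oct-4-en-3-one, ring stereocentres as in 18 | COC1=CC(=O)O[C@]2(CCc3ccccc3)[C@H]1[C@H](c1ccccc1)[C@H]2c1cc(O)cc(=O)o1
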